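**Retrosynthetic overview**
- The target is three six-membered rings joined by two CH2 bridges: ring A (butyrylfilicinic acid), ring B (butyrylphloroglucinol) and ring C (C-methyl butyrylphloroglucinol). Each bridge is cut between its CH2 and a carbon nucleophile, with a phenolic Mannich base as the CH2 donor (A–CH2–B from 17 + 18 in the last step, B–CH2–C from 13 + 15 before it).
- The strategy rests on ring C: the ring carbon bearing the butyryl C=O is bonded to a ring carbon bearing OH, and its other ring neighbour also bears oxygen. A 3-alkoxyaryne gives exactly this pattern when butyric acid adds O and acyl across the triple bond, so the aryl–O and aryl–C(=O) bonds are disconnected to silyl triflate 8 and butyric acid 9.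
- Silyl triflate 8 comes from 2,6-dimethoxytoluene in three steps: C–H borylation/oxidation to the phenol, ortho-bromination, then O-silylation, retro-Brook shift and triflation.
- No ring is built in the route. Ring C comes from 2,6-dimethoxytoluene, rings B and A from phloroglucinol (ring A by gem-dimethylation of 15). The rings are joined in the order C, then B, then A.

Key step: step 4

Remark on the chemistry: ring A is drawn as one tautomer of an enolised β-triketone; the tautomers interconvert and the target has no stereocentre, so no stereocontrol is required.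
Remark on the chemistry: the two ring C oxygens that must stay masked during aryne generation are carried as the methyl ethers already present in commercial 2,6-dimethoxytoluene and are cleaved with BBr3 directly after the key step; the fragment unions are then run on free phenols, ring C having only one open carbon.

Step 1
Reactants: 1 2,6-dimethoxytoluene (1,3-dimethoxy-2-methylbenzene)
Product: 3 3,5-dimethoxy-4-methylphenol, via aryl pinacol boronate 2 (not isolated)
Conditions: [Ir(OMe)(cod)]2 (1.5 mol%), dtbpy (3 mol%), B2pin2 (0.6 equiv), THF, 80 °C; then Oxone (2KHSO5·KHSO4·K2SO4, 1.2 equiv), acetone/H2O, rt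
Reagents that add atoms: bis(pinacolato)diboron, CC1(C)OB(OC1(C)C)B1OC(C)(C)C(C)(C)O1; Oxone (potassium peroxymonosulfate), [K+].[O-]S(=O)(=O)OO
Why: Iridium-catalysed aromatic C–H borylation is governed by sterics and should occur at the only ring C–H without an ortho substituent (para to the methyl group), and oxidation of the aryl boronate with Oxone in the same flask should give the phenol (one-pot C–H borylation/oxidation).

Step 2
Reactants: 3 3,5-dimethoxy-4-methylphenol
Product: 4 2-bromo-3,5-dimethoxy-4-methylphenol
Conditions: NBS (1.0 equiv), CH2Cl2, −78 → −20 °C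
Reagents that add atoms: N-bromosuccinimide, O=C1CCC(=O)N1Br
Why: Electrophilic aromatic bromination; the para position is blocked by methyl and the two open carbons are equivalent, so one equivalent of NBS at low temperature should give the mono-ortho-bromophenol.

Step 3
Reactants: 4 2-bromo-3,5-dimethoxy-4-methylphenol
Product: 8 3,5-dimethoxy-4-methyl-2-(trimethylsilyl)phenyl trifluoromethanesulfonate, via aryl trimethylsilyl ether 5 (not isolated), via aryllithium 6 (not isolated), via lithium 2-silylphenoxide 7 (not isolated)
Conditions: (Me3Si)2NH, THF, 70 °C, then evaporation; n-BuLi (1.1 equiv), THF, −100 → −78 °C; Tf2O (1.2 equiv), −100 °C → rt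
Reagents that add atoms: hexamethyldisilazane, C[Si](C)(C)N[Si](C)(C)C; trifluoromethanesulfonic anhydride, O=S(=O)(OS(=O)(=O)C(F)(F)F)C(F)(F)F
Why: O-silylation, bromine–lithium exchange, anionic 1,3 O→C silyl migration (retro-Brook rearrangement) and O-triflation of the resulting phenoxide form the standard one-pot route to ortho-silylaryl triflates, and the methyl ethers are inert to each of these operations.

Step 4
Reactants: 8 3,5-dimethoxy-4-methyl-2-(trimethylsilyl)phenyl trifluoromethanesulfonate; 9 butyric acid
Product: 11 1-(6-hydroxy-2,4-dimethoxy-3-methylphenyl)butan-1-one, via 3,5-dimethoxy-4-methylbenzyne 10 (not isolated)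
Conditions: 8 (1.3 equiv), 9 (1.0 equiv), CsF (4 equiv), THF, 125 °C, sealed tube
Reagents that add atoms: none
Why: CsF removes the trimethylsilyl group of 8 with loss of triflate to give aryne 10, whose triple bond lies between the former C–OTf carbon (flanked by C–H) and the former C–Si carbon (flanked by a methoxy-bearing carbon); cesium butanoate adds through oxygen to the first of these, and the aryl anion generated on the second attacks the neighbouring ester carbonyl, passing through a strained four-membered alkoxide that opens to the chelated ortho-butyryl phenoxide, protonated on work-up. The closest known reaction type is the formal insertion of arynes generated from ortho-silylaryl triflates into the C–O bond of carboxylic acids, which delivers ortho-hydroxyaryl ketones and can be viewed as an intermolecular counterpart of the anionic Fries shift. No ring of the product is closed (the four-membered ring is only transient) and no stereocentre is created. Regioselectivity is required and should come from the methoxy group beside the triple bond: its inductive withdrawal distorts the aryne so that the oxygen nucleophile bonds to the distal, less hindered carbon and the negative charge, and with it the acyl group, appears next to the methoxy group. Chemoselectivity for acyl transfer over protonation of the aryl anion (which would stop at the aryl butanoate) is also required; the acid as limiting component, an aprotic solvent, excess CsF and 125 °C should favour the shift.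

Step 5
Reactants: 11 1-(6-hydroxy-2,4-dimethoxy-3-methylphenyl)butan-1-one
Product: 12 1-(2,4,6-trihydroxy-3-methylphenyl)butan-1-one
Conditions: BBr3 (5 equiv), CH2Cl2, −78 °C → rt; MeOH, then H2O
Reagents that add atoms: none
Why: Lewis-acid cleavage of aryl methyl ethers with BBr3, in which the ether ortho to the ketone is cleaved with chelation assistance and the para ether by the excess reagent, should leave the aryl ketone untouched and give the free C-methyl acylphloroglucinol.

Step 6
Reactants: 12 1-(2,4,6-trihydroxy-3-methylphenyl)butan-1-one
Product: 13 1-[3-[(dimethylamino)methyl]-2,4,6-trihydroxy-5-methylphenyl]butan-1-one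
Conditions: [Me2N=CH2]I (1.2 equiv), NaHCO3, MeCN, 0 °C → rt; used without chromatography
Reagents that add atoms: N,N-dimethylmethaniminium iodide, C=[N+](C)C.[I-]
Why: Mannich aminomethylation of a phenol with a preformed iminium salt; 12 has a single unsubstituted ring carbon, flanked by two hydroxyl groups, so one product is expected.

Step 7
Reactants: 14 phloroglucinol (benzene-1,3,5-triol)
Product: 15 1-(2,4,6-trihydroxyphenyl)butan-1-one (butyrylphloroglucinol)
Conditions: PrCOCl (1.05 equiv), AlCl3 (3 equiv), PhNO2, rt → 60 °C; aq. HCl
Reagents that add atoms: butanoyl chloride, CCCC(=O)Cl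
Why: Friedel–Crafts C-acylation of phloroglucinol; the first acyl group deactivates the ring, so mono-acylation should dominate.

Step 8
Reactants: 13 1-[3-[(dimethylamino)methyl]-2,4,6-trihydroxy-5-methylphenyl]butan-1-one; 15 1-(2,4,6-trihydroxyphenyl)butan-1-one
Product: 16 1-[3-[(3-butanoyl-2,4,6-trihydroxyphenyl)methyl]-2,4,6-trihydroxy-5-methylphenyl]butan-1-one
Conditions: 15 (4 equiv), 1,4-dioxane, 90 °C, N2
Reagents that add atoms: none
Why: Thermal loss of dimethylamine from the hydroxybenzylamine should give a quinone methide that is trapped at carbon by the acylphloroglucinol (Michael-type C-alkylation); 13 has no free ring carbon and cannot self-condense, and the excess of 15 should hold the reaction at mono-alkylation.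

Step 9
Reactants: 16 1-[3-[(3-butanoyl-2,4,6-trihydroxyphenyl)methyl]-2,4,6-trihydroxy-5-methylphenyl]butan-1-one
Product: 17 1-[3-[[3-butanoyl-5-[(dimethylamino)methyl]-2,4,6-trihydroxyphenyl]methyl]-2,4,6-trihydroxy-5-methylphenyl]butan-1-one
Conditions: [Me2N=CH2]I (1.1 equiv), NaHCO3, MeCN, 0 °C → rt
Reagents that add atoms: N,N-dimethylmethaniminium iodide, C=[N+](C)C.[I-]
Why: Mannich aminomethylation at the single remaining ring C–H of the dimer, which sits on ring B between two hydroxyl groups; the mild base and low temperature should leave the existing bridge untouched.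

Step 10
Reactants: 15 1-(2,4,6-trihydroxyphenyl)butan-1-one
Product: 18 2-butanoyl-3,5-dihydroxy-6,6-dimethylcyclohexa-2,4-dien-1-one (butyrylfilicinic acid)
Conditions: MeI (2.2 equiv), NaOMe, MeOH, 0 °C → rt; aq. HCl
Reagents that add atoms: iodomethane, CI
Why: Base-mediated dearomatising geminal C-methylation of an acylphloroglucinol, the classical entry to acylfilicinic acids; selectivity over mono- and tri-methylation is moderate, but it is spent on inexpensive material and the acidic product should be separable.

Step 11
Reactants: 17 1-[3-[[3-butanoyl-5-[(dimethylamino)methyl]-2,4,6-trihydroxyphenyl]methyl]-2,4,6-trihydroxy-5-methylphenyl]butan-1-one; 18 2-butanoyl-3,5-dihydroxy-6,6-dimethylcyclohexa-2,4-dien-1-one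
Product: 19 2-butanoyl-4-[[3-butanoyl-5-[(3-butanoyl-2,4,6-trihydroxy-5-methylphenyl)methyl]-2,4,6-trihydroxyphenyl]methyl]-3,5-dihydroxy-6,6-dimethylcyclohexa-2,4-dien-1-one (CNP0086105.0)
Conditions: 18 (1.5 equiv), 1,4-dioxane, 70 °C, N2; dilute aq. HCl work-up
Reagents that add atoms: none
Why: The strongly acidic triketone protonates the Mannich base, the ammonium group leaves to give the ring B quinone methide, and C-4 of 18 (the carbon between its two enolic carbons) should add in a Michael-type C-alkylation; neither partner has another free carbon.

**Compound list**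
1 | 2,6-dimethoxytoluene (1,3-dimethoxy-2-methylbenzene) | COc1cccc(OC)c1C | starting material
2 | 2-(3,5-dimethoxy-4-methylphenyl)-4,4,5,5-tetramethyl-1,3,2-dioxaborolane | COc1cc(B2OC(C)(C)C(C)(C)O2)cc(OC)c1C | intermediate (not isolated)
3 | 3,5-dimethoxy-4-methylphenol | COc1cc(O)cc(OC)c1C | intermediate
4 | 2-bromo-3,5-dimethoxy-4-methylphenol | Cc1c(OC)cc(O)c(Br)c1OC | intermediate
5 | (2-bromo-3,5-dimethoxy-4-methylphenoxy)trimethylsilane | Cc1c(OC)cc(O[Si](C)(C)C)c(Br)c1OC | intermediate (not isolated)
6 | {2,4-dimethoxy-3-methyl-6-[(trimethylsilyl)oxy]phenyl}lithium | [Li]c1c(O[Si](C)(C)C)cc(OC)c(C)c1OC | intermediate (not isolated)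
7 | lithium 3,5-dimethoxy-4-methyl-2-(trimethylsilyl)phenoxide | [Li+].[O-]c1cc(OC)c(C)c(OC)c1[Si](C)(C)C | intermediate (not isolated)
8 | 3,5-dimethoxy-4-methyl-2-(trimethylsilyl)phenyl trifluoromethanesulfonate | Cc1c(OC)cc(OS(=O)(=O)C(F)(F)F)c([Si](C)(C)C)c1OC | intermediate
9 | butyric acid | CCCC(=O)O | starting material
10 | 3,5-dimethoxy-4-methylbenzyne (3,5-dimethoxy-4-methyl-1,2-didehydrobenzene) | CC1=C(OC)C#CC=C1OC | intermediate (not isolated)
11 | 1-(6-hydroxy-2,4-dimethoxy-3-methylphenyl)butan-1-one | CCCC(=O)c1c(O)cc(OC)c(C)c1OC | intermediate
12 | 1-(2,4,6-trihydroxy-3-methylphenyl)butan-1-one | CCCC(=O)c1c(O)cc(O)c(C)c1O | intermediate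
13 | 1-[3-[(dimethylamino)methyl]-2,4,6-trihydroxy-5-methylphenyl]butan-1-one | CCCC(=O)c1c(O)c(CN(C)C)c(O)c(C)c1O | intermediate
14 | phloroglucinol (benzene-1,3,5-triol) | Oc1cc(O)cc(O)c1 | starting material
15 | 1-(2,4,6-trihydroxyphenyl)butan-1-one | CCCC(=O)c1c(O)cc(O)cc1O | intermediate
16 | 1-[3-[(3-butanoyl-2,4,6-trihydroxyphenyl)methyl]-2,4,6-trihydroxy-5-methylphenyl]butan-1-one | CCCC(=O)c1c(O)c(Cc2c(O)cc(O)c(C(=O)CCC)c2O)c(O)c(C)c1O | intermediate
17 | 1-[3-[[3-butanoyl-5-[(dimethylamino)methyl]-2,4,6-trihydroxyphenyl]methyl]-2,4,6-trihydroxy-5-methylphenyl]butan-1-one | CCCC(=O)c1c(O)c(Cc2c(O)c(CN(C)C)c(O)c(C(=O)CCC)c2O)c(O)c(C)c1O | intermediate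
18 | 2-butanoyl-3,5-dihydroxy-6,6-dimethylcyclohexa-2,4-dien-1-one | CCCC(=O)C1=C(O)C=C(O)C(C)(C)C1=O | intermediate
19 | 2-butanoyl-4-[[3-butanoyl-5-[(3-butanoyl-2,4,6-trihydroxy-5-methylphenyl)methyl]-2,4,6-trihydroxyphenyl]methyl]-3,5-dihydroxy-6,6-dimethylcyclohexa-2,4-dien-1-one | CCCC(=O)C1=C(O)C(Cc2c(O)c(Cc3c(O)c(C)c(O)c(C(=O)CCC)c3O)c(O)c(C(=O)CCC)c2O)=C(O)C(C)(C)C1=O | target

**Step count**
Total: 11 steps. Longest linear sequence: 9 steps (steps 1–6, 8, 9, 11); steps 7 and 10 supply rings B and A.

**Steps most likely to fail**

Step 4. The aryl anion formed after carboxylate addition may be protonated faster than it attacks the ester carbonyl, so that only O-arylation occurs, or the hindered, electron-rich aryne may be consumed in other ways before the acid adds. The fallback sets out from phenol 3 and replaces the aryne by classical electrophilic acyl transfer. O-Acylation of 3 with butanoyl chloride (pyridine, CH2Cl2, 0 °C) should give 3,5-dimethoxy-4-methylphenyl butanoate F1. Fries rearrangement of F1 with TiCl4 (1.2 equiv, CH2Cl2, 0 °C → rt; aq. HCl) should move the acyl group to one of the two equivalent ortho carbons, the para carbon being blocked by methyl, and return to the route at ketone 11.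

Step 8. Ring B may be alkylated a second time at its other free carbon by the ring C quinone methide, or amine loss may be slow enough for bridge exchange and other side reactions to take over. The fallback sets out from Mannich base 13 and changes the order of assembly so that the valuable ring C donor meets a partner with only one free carbon. Rings B and A are joined first: 15 (in excess) and 18 with aqueous formaldehyde in dilute aqueous KOH at 0 °C (the classical methylene-bis condensation of acylphloroglucinols) should give 2-butanoyl-4-[(3-butanoyl-2,4,6-trihydroxyphenyl)methyl]-3,5-dihydroxy-6,6-dimethylcyclohexa-2,4-dien-1-one F2. The statistical problem is thereby moved onto two inexpensive early compounds. Heating F2 with 13 in 1,4-dioxane should then give target 19 directly, bypassing 16 and 17.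

Step 11. Under amine and heat the methylene bridges may cleave reversibly by retro-Michael reaction, so that rings are exchanged and symmetrical by-products form in the last step. The fallback sets out from dimer 16 and brings the bridging carbon in at the aldehyde oxidation level, firmly bonded to ring B. Vilsmeier–Haack formylation of 16 (POCl3, DMF, EtOAc, 0 °C → rt, then water) at the free carbon of ring B should give 3-butanoyl-5-[(3-butanoyl-2,4,6-trihydroxy-5-methylphenyl)methyl]-2,4,6-trihydroxybenzaldehyde F3. Three-component reductive alkylation of 18 with F3 and Hantzsch ester (cat. L-proline, CH2Cl2/EtOH, rt; Knoevenagel condensation followed by conjugate hydride transfer) should then give target 19.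

**Further compounds**
F1 | step 4 | 3,5-dimethoxy-4-methylphenyl butanoate | CCCC(=O)Oc1cc(OC)c(C)c(OC)c1
F2 | step 8 | 2-butanoyl-4-[(3-butanoyl-2,4,6-trihydroxyphenyl)methyl]-3,5-dihydroxy-6,6-dimethylcyclohexa-2,4-dien-1-one | CCCC(=O)C1=C(O)C(Cc2c(O)cc(O)c(C(=O)CCC)c2O)=C(O)C(C)(C)C1=O
F3 | step 11 | 3-butanoyl-5-[(3-butanoyl-2,4,6-trihydroxy-5-methylphenyl)methyl]-2,4,6-trihydroxybenzaldehyde | CCCC(=O)c1c(O)c(Cc2c(O)c(C=O)c(O)c(C(=O)CCC)c2O)c(O)c(C)c1O
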